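## The problem

Target **45** is a 6,8-diformyl-5,7-dihydroxychroman whose pyran ring is trans-fused along C7–C8 to a ten-membered carbocycle. The numbering used throughout is: C1 (exocyclic methylene), C2=C3 (Z alkene), C4 (2-hydroxypropan-2-yl), C5, C6, C7 (methyl-bearing ether carbon), C8 (ring-fusion CH), C9, C10, and C11 (benzylic CH with isobutyl). The arene is Ar1 (bonded to C11), Ar2 (ether oxygen), Ar3 (CHO), Ar4 (OH), Ar5 (CHO), Ar6 (OH), and the target is 4R,7R,8S,11R.

C11, C8 and C7 are contiguous on the pyran ring. C8 and C11 form a vicinal pair that one sigmatropic event can set from a single carbinol centre at C6. The two C7 epimers differ only by exchange of CH3 and the C6 methylene, so C8 cannot be trusted to control C7; a reagent-controlled, stereospecific C–O bond formation is needed. C4 is too remote to be controlled by the others and needs its own asymmetric step.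

The fragile groups are the two aryl aldehydes and acidic phenols (no carbonyl olefination, hydride or organometallic chemistry once they exist), the tertiary alcohol, the tertiary alkyl aryl ether at C7 (ionised by strong Lewis acids), and the diene (acid, electrophiles, heat). The ten-membered ring adds strain and an entropic penalty to any late closure.

The feature that opens the key step is the arene pattern: a 2-alkylphloroglucinol in which only the Ar2 oxygen is etherified and Ar3 and Ar5 are the only carbon-substituted positions besides Ar1. A benzannulation that builds this ring from a chain-bearing cyclobutenone and an alkoxyacetylene delivers exactly the Ar2 oxygen as the one free hydroxyl, the other two oxygens as ethers, and Ar3/Ar5 unsubstituted.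

## Retrosynthesis

**45 ⇒ 43 (C2=C3 and C1=CH2).** The diene is the most sensitive element, so it is made last. Cutting C2=C3 with transfer of a methylene to C1 is the retron of an enyne metathesis between a terminal alkyne (C1≡C2) and a vinyl group on C4. Against C–C couplings at C1–C2, this needs only two inert spectators (vinyl, silyl-protected alkyne) that can be carried from the first steps, and ruthenium carbenes tolerate phenols and aldehydes. The forward step must close in the endo sense, give the Z alkene, and beat oligomerisation.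

**43 ⇒ 42 ⇒ 41 ⇒ 38 ⇒ 37 (Ar3–CHO, Ar5–CHO, two O–ethyl bonds).** The arene is completed before the diene exists. Formyl groups are introduced through dibromide **38** and bromine–lithium exchange rather than with a Lewis-acid formylation, because the C7–O ether and the tertiary silyl ether would not reliably survive TiCl4-type conditions. De-ethylation is placed after formylation, where ortho/para formyl groups turn the ethers into good SN2 substrates for thiolate. Boron halides are avoided because they would open the chelated tertiary C7–O bond. Fluoride then frees alkyne and alcohol (**42 ⇒ 43**).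

**37 ⇒ 36 ⇒ 34 ⇒ 32 ⇒ 31 ⇒ 30 (O–C7).** Direct acid-catalysed addition of the phenol across C6=C7 would pass through a planar C7 cation with no reliable facial bias. Instead the E alkene is epoxidised under reagent control (**32**), and the phenol opens the epoxide at the tertiary carbon with inversion (**34**), which fixes C7 stereospecifically. The price is a C6 hydroxyl, removed by Barton–McCombie reduction via xanthate **36**. The phenol is masked as silyl ether **31** during the oxidation.

**30 ⇒ 25 + 23 (Ar2–Ar3, Ar4–Ar5; benzene ring).** This is the key disconnection. Against attaching the chain to a preformed phloroglucinol (which would not control C11 and would need the three oxygens differentiated), the benzannulation removes the arene altogether. It returns aliphatic cyclobutenone **25** and ethoxyacetylene **23**, and it differentiates the oxygens by construction. The forward reaction must be regioselective and must leave C8, C11 and the chain unsaturation alone.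

**25 ⇒ 22 + 23 ⇒ 20.** The cyclobutenone is the (2+2) adduct of an alkylketene and **23**. The ketene comes from Wolff rearrangement of diazoketone **22**, so the diazomethane carbon becomes Ar1 and the carboxyl carbon of acid **20** becomes Ar2.

**20 ⇒ 18 ⇒ 16 + 17 (C8–C11).** An Ireland–Claisen rearrangement of 4-methylpentanoate **18** forms C8–C11, sets both centres from the C6 carbinol, and leaves the E C6=C7 alkene needed later. No aldol or alkylation route delivers all three features in one step.

**16 ⇒ 15 ⇒ 14 ⇒ 5 + 12 (C5–C6).** Alkyllithium addition to enal **12** joins the two halves. The C6 configuration is then set by catalyst-controlled reduction of enone **15**, independent of C4.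

**5 ⇒ 4 ⇒ 3 ⇒ 2 ⇒ 1 and 12 ⇒ 10 + 11; 10 ⇒ 9 ⇒ 6 + 7.** C4 comes from Sharpless epoxidation of prenol **1** and vinyl-cuprate opening at C2; the vinyl group introduced is the one used in the last step. Enal **12** comes from E-selective Wittig olefination of alkynal **10**, itself from silylacetylene **6** and oxetane **7**.

## Roads not taken

**Alternative 1:** Intramolecular Stille coupling at C1–C2. A C1 enol triflate on the C8 side chain and a Z-alkenylstannane at C2 on the C4 side chain would be joined with Pd(PPh3)4 and LiCl to give **A1**, the complete carbocycle on a dimethoxychroman. Its merit is real: the Z geometry is carried in by the stannane and the exocyclic methylene by the triflate, so the diene geometry is more certain than in a metathesis closure. Its weak points for this target are three. The kinetic enol triflate and the Z-stannane must be built late on a fully elaborated chroman. The ring strain is the same. Most seriously, **A1** still lacks both formyl groups and carries methyl ethers, so formylation and demethylation would have to be run on the diene. The chosen plan gives up the geometric certainty of the Stille coupling, and sets against it an order of events in which the diene is formed last on the finished arene, from two spectators that need no late functional-group work.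

**Alternative 2:** Asymmetric allylic etherification at C7. Zerovalent palladium from Pd2(dba)3 with a chiral diaminocyclohexane bis(2-diphenylphosphinobenzamide) ligand would ionise a C5 allylic carbonate; the Ar2 phenoxide would attack C7 to give **A2**, a 2-methyl-2-vinylchroman. For C7 this road is better: one catalytic step sets the quaternary centre, where the chosen route needs five steps (16–20). Its weak points are that **A2** carries only a vinyl group on C7, so the C5–C4 unit with its stereocentre must be attached afterwards next to a quaternary carbon; the ligand must override the adjacent C8/C11 centres; and the arene and its oxygen pattern still have to come from somewhere. The chosen plan sets against the shorter C7 step the fact that the whole C4–C6 chain, with C4 fixed, is already in place when C7 is formed, and that the same plan also delivers the differentiated arene.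

**Alternative 3:** Alkoxy-radical ring expansion. A C1 alkoxy radical on a tetracyclic precursor with an extra C1–C6 bond (CeCl3, violet light, thiol) would undergo β-scission of C1–C6 and give **A3**, the ten-membered cis-enone. Its merit is that the medium ring is never closed: two six-membered rings are made and one bond is cut, and the cis enone geometry comes from the ring. Its weak points are the cost of building a tetracyclic precursor with two extra stereocentres only to destroy them; the C6 radical that is formed sits β to the C7 aryl ether and could expel the aryloxy group; and **A3** still needs methylenation of the C1 ketone and the whole arene end game in the presence of the enone or diene. On ring formation alone this road is at least as safe as metathesis. The chosen plan answers with a much shorter path to the cyclisation substrate and with a diene that is made after every harsh step.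

Key step: step 15

## Notation and remarks

- "Chain Q" is the C11–C1 unit of acid **20**, attached through C11: C11H(isobutyl)–C8H[CH2CH2C≡C–Si(i-Pr)3]–C7(CH3)=C6H–C5H2–C4H(CH=CH2)–C(CH3)2OSiEt3, E at C6=C7, configuration 4R,8S,11R.
- Chroman names use chroman locants: C2 = C7, C3 = C8, C4 = C11, C5 = Ar6, C6 = Ar5, C7 = Ar4, C8 = Ar3.
- Remark: alcohol **14** (at C6), cyclobutenone **25** and dienone **29** (at the ring CH) form as mixtures at centres that are removed later; their SMILES leave those centres open.
- Remark: ethoxyacetylene **23** is used as its commercial hexane solution.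

## Route

Step 1
Reactants: 1 prenol (3-methylbut-2-en-1-ol)
Product: 2 (R)-(3,3-dimethyloxiran-2-yl)methanol
Conditions: Ti(OiPr)4 (10 mol%), D-(−)-diisopropyl tartrate (12 mol%), t-BuOOH, 4 Å molecular sieves, CH2Cl2, −20 °C
Reagents that add atoms: tert-butyl hydroperoxide, CC(C)(C)OO
Why: Sharpless asymmetric epoxidation of a primary allylic alcohol; the D-(−)-tartrate should give the 2R epoxide (the L-(+)-ester gives 2S in this substrate class), which fixes the future C4.

Step 2
Reactants: 2 (R)-(3,3-dimethyloxiran-2-yl)methanol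
Product: 3 (S)-2-ethenyl-3-methylbutane-1,3-diol
Conditions: CH2=CHMgBr (3 equiv), CuI (10 mol%), THF, −30 → 0 °C
Reagents that add atoms: vinylmagnesium bromide, C=C[Mg]Br
Why: Copper-catalysed SN2 opening of a 2,3-epoxy alcohol by a Grignard reagent; the tertiary C3 is closed to substitution, so the vinyl group enters at C2 with inversion and sets C4 (S here, R once the substituent priorities change).

Step 3
Reactants: 3 (S)-2-ethenyl-3-methylbutane-1,3-diol
Product: 4 (R)-3-(iodomethyl)-2-methylpent-4-en-2-ol
Conditions: I2, PPh3, imidazole, CH2Cl2, 0 °C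
Reagents that add atoms: iodine, II
Why: Appel-type iodination converts only the primary hydroxyl; the tertiary alcohol is not activated under these conditions.

Step 4
Reactants: 4 (R)-3-(iodomethyl)-2-methylpent-4-en-2-ol
Product: 5 (R)-triethyl{[3-(iodomethyl)-2-methylpent-4-en-2-yl]oxy}silane
Conditions: Et3SiOTf, 2,6-lutidine, CH2Cl2, −78 → 0 °C
Reagents that add atoms: triethylsilyl trifluoromethanesulfonate, CC[Si](CC)(CC)OS(=O)(=O)C(F)(F)F
Why: Silylation of a hindered tertiary alcohol with a silyl triflate; the triethylsilyl ether should survive the organolithium, enolate, ketene and radical steps and is removed by fluoride in step 24.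

Step 5
Reactants: 6 ethynyltriisopropylsilane; 7 oxetane
Product: 9 5-(triisopropylsilyl)pent-4-yn-1-ol, via lithium (triisopropylsilyl)acetylide 8 (not isolated)
Conditions: n-BuLi, THF, −78 °C; then 7, BF3·OEt2, −78 °C
Reagents that add atoms: none
Why: BF3-promoted opening of oxetane by a lithium acetylide (Yamaguchi-type alkynylation) gives the C2–C1–C10–C9–C8 chain in one step.

Step 6
Reactants: 9 5-(triisopropylsilyl)pent-4-yn-1-ol
Product: 10 5-(triisopropylsilyl)pent-4-ynal
Conditions: Dess–Martin periodinane, NaHCO3, CH2Cl2, 0 °C → rt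
Reagents that add atoms: none
Why: Dess–Martin oxidation of a primary alcohol to the aldehyde; the silylalkyne is inert.

Step 7
Reactants: 10 5-(triisopropylsilyl)pent-4-ynal; 11 2-(triphenylphosphoranylidene)propanal
Product: 12 (E)-2-methyl-7-(triisopropylsilyl)hept-2-en-6-ynal
Conditions: toluene, 90 °C
Reagents that add atoms: none
Why: Wittig olefination with a stabilised formyl ylide should give the E enal (formyl trans to the chain), which fixes the C7=C8 geometry that the Claisen step needs.

Step 8
Reactants: 5 (R)-triethyl{[3-(iodomethyl)-2-methylpent-4-en-2-yl]oxy}silane; 12 (E)-2-methyl-7-(triisopropylsilyl)hept-2-en-6-ynal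
Product: 14 (3R,6E)-3-ethenyl-2,6-dimethyl-2-(triethylsilyloxy)-11-(triisopropylsilyl)undec-6-en-10-yn-5-ol (C6 epimers; undecane C5 = C6), via alkyllithium 13 (not isolated)
Conditions: t-BuLi (2.1 equiv), Et2O–pentane, −78 °C; then 12, −78 °C; aq. NH4Cl
Reagents that add atoms: none
Why: Iodine–lithium exchange gives the primary alkyllithium, which adds 1,2 to the enal and forms C5–C6; the C6 epimers are carried on because the centre is reset in steps 9 and 10.

Step 9
Reactants: 14 (3R,6E)-3-ethenyl-2,6-dimethyl-2-(triethylsilyloxy)-11-(triisopropylsilyl)undec-6-en-10-yn-5-ol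
Product: 15 (3R,6E)-3-ethenyl-2,6-dimethyl-2-(triethylsilyloxy)-11-(triisopropylsilyl)undec-6-en-10-yn-5-one
Conditions: Dess–Martin periodinane, NaHCO3, CH2Cl2, 0 °C
Reagents that add atoms: none
Why: Oxidation of the allylic alcohol to the α-methyl enone erases the uncontrolled C6 centre.

Step 10
Reactants: 15 (3R,6E)-3-ethenyl-2,6-dimethyl-2-(triethylsilyloxy)-11-(triisopropylsilyl)undec-6-en-10-yn-5-one
Product: 16 (3R,5S,6E)-3-ethenyl-2,6-dimethyl-2-(triethylsilyloxy)-11-(triisopropylsilyl)undec-6-en-10-yn-5-ol (6S in the C numbering)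
Conditions: (R)-2-methyl-CBS-oxazaborolidine (0.5 equiv), catecholborane, toluene, −78 °C
Reagents that add atoms: none
Why: Corey–Bakshi–Shibata reduction of an enone with the alkenyl group as the large substituent; the R catalyst should deliver the 6S alcohol, and catecholborane does not hydroborate the vinyl group at this temperature.

Step 11
Reactants: 16 (3R,5S,6E)-3-ethenyl-2,6-dimethyl-2-(triethylsilyloxy)-11-(triisopropylsilyl)undec-6-en-10-yn-5-ol; 17 4-methylpentanoic acid
Product: 18 (3R,5S,6E)-3-ethenyl-2,6-dimethyl-2-(triethylsilyloxy)-11-(triisopropylsilyl)undec-6-en-10-yn-5-yl 4-methylpentanoate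
Conditions: EDC·HCl, DMAP, CH2Cl2, rt
Reagents that add atoms: none
Why: Carbodiimide (Steglich-type) esterification of a secondary allylic alcohol with retention at C6.

Step 12
Reactants: 18 (3R,5S,6E)-3-ethenyl-2,6-dimethyl-2-(triethylsilyloxy)-11-(triisopropylsilyl)undec-6-en-10-yn-5-yl 4-methylpentanoate
Product: 20 (2R,3S,4E,7R)-7-ethenyl-4,8-dimethyl-2-(2-methylpropyl)-8-(triethylsilyloxy)-3-[4-(triisopropylsilyl)but-3-yn-1-yl]non-4-enoic acid (Q–CO2H), via silyl ketene acetal 19 (not isolated)
Conditions: LDA, Me3SiCl (internal quench), THF, −78 °C → rt; brief dilute aq. HCl work-up (pH 4)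
Reagents that add atoms: chlorotrimethylsilane, C[Si](C)(C)Cl (silicon retained only in 19)
Why: Ireland–Claisen rearrangement: LDA in THF gives the E silyl ketene acetal (isobutyl trans to OSi), which rearranges through a chair with the C5 substituent of C6 equatorial. The 6S carbinol and the E C7=C8 alkene should give the anti 8S,11R pair and the E C6=C7 alkene.

Step 13
Reactants: 20 Q–CO2H
Product: 22 1-diazo-3-substituted ketone Q–C(=O)CHN2, via acid chloride 21 (not isolated)
Conditions: 1-chloro-N,N,2-trimethylprop-1-en-1-amine, CH2Cl2, 0 °C → rt; then CH2N2 (3 equiv), Et2O, 0 °C → rt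
Reagents that add atoms: 1-chloro-N,N,2-trimethylprop-1-en-1-amine, CC(C)=C(Cl)N(C)C (chlorine retained only in 21); diazomethane, C=[N+]=[N-]
Why: Neutral acid chloride formation with Ghosez's reagent (no free HCl for the silyl ether, no amine base to epimerise C11 through a ketene), then acylation of diazomethane as in the first stage of an Arndt–Eistert sequence.

Step 14
Reactants: 22 Q–C(=O)CHN2; 23 ethoxyacetylene
Product: 25 3-ethoxy-4-Q-cyclobut-2-en-1-one (ring CH as a mixture), via alkylketene 24 (not isolated)
Conditions: hν (350 nm, Pyrex), 23 (5 equiv), CH2Cl2, 0 °C → rt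
Reagents that add atoms: none
Why: Photochemical Wolff rearrangement (1,2-shift of C11 with retention) gives the monoalkylketene, which is trapped in situ by the ynol ether in a regioselective ketene–alkyne (2+2) cycloaddition (alkyne CH carbon to the ketene carbonyl carbon).

Step 15
Reactants: 25 3-ethoxy-4-Q-cyclobut-2-en-1-one; 23 ethoxyacetylene
Product: 30 3,5-diethoxy-2-Q-phenol (free hydroxyl on Ar2), via vinylketene 26 (not isolated), via alkenylcyclobutenone 27 (not isolated), via dienylketene 28 (not isolated), via cyclohexadienone 29 (not isolated)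
Conditions: 23 (3 equiv), toluene, 80 °C, sealed tube; then K2CO3, MeOH, rt
Reagents that add atoms: none
Why: Danheiser benzannulation: the cyclobutenone opens by four-electron conrotatory ring opening (C11 substituent outward) to vinylketene 26, which adds ethoxyacetylene in a (2+2) cycloaddition to give 27; a second four-electron opening gives dienylketene 28, six-electron disrotatory electrocyclisation closes the benzene ring (29), and tautomerisation gives phenol 30. The closest known reaction type is the thermal aromatic annulation of cyclobutenones, 3-alkoxy ones included, with alkoxy- and siloxyacetylenes to resorcinol and phloroglucinol ethers. The new skeletal bonds are Ar2–Ar3 and Ar4–Ar5; four arene carbons come from 25 (carbonyl carbon to Ar2, ring CH to Ar1) and two from the alkyne (Ar3, Ar4). No stereocentre is formed, the ring CH of 25 disappears, and C8 and C11 are not enolisable under the neutral conditions. The selectivity that matters is regiochemical: the nucleophilic CH carbon of the ynol ether bonds to the ketene carbonyl carbon, so the hydroxyl ends on Ar2 next to the chain, the ethoxy groups on Ar4 and Ar6, and Ar3 and Ar5 stay free. Chemoselectivity over the vinyl group, the trisubstituted alkene and the silylalkyne rests on the much higher ketenophilicity of the ynol ether, used in excess. Aryl esters formed from 30 and ketene 26 are cleaved by the methanolic carbonate treatment.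

Step 16
Reactants: 30 3,5-diethoxy-2-Q-phenol
Product: 31 tert-butyl(3,5-diethoxy-2-Q-phenoxy)dimethylsilane
Conditions: t-BuMe2SiOTf, 2,6-lutidine, CH2Cl2, 0 °C
Reagents that add atoms: tert-butyldimethylsilyl trifluoromethanesulfonate, CC(C)(C)[Si](C)(C)OS(=O)(=O)C(F)(F)F
Why: Silylation masks the electron-rich phenol against the oxidant and the basic buffer of step 17.

Step 17
Reactants: 31 tert-butyl(3,5-diethoxy-2-Q-phenoxy)dimethylsilane
Product: 32 (6R,7R)-epoxide of 31 (oxirane across C6–C7, otherwise unchanged)
Conditions: D-fructose-derived Shi ketone (0.3 equiv), Oxone (2KHSO5·KHSO4·K2SO4), K2CO3, Bu4NHSO4, aq. Na2B4O7–EDTA buffer, MeCN–CH2(OMe)2, 0 °C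
Reagents that add atoms: potassium peroxymonosulfate, [K+].[O-]S(=O)(=O)OO
Why: Shi asymmetric epoxidation of the E-trisubstituted alkene; the dioxirane from the D-fructose-derived ketone should give the 6R,7R epoxide under reagent control, while the vinyl group and the silylalkyne react far more slowly.

Step 18
Reactants: 32 (6R,7R)-epoxide of 31
Product: 34 (2S,3S,4R)-5,7-diethoxy-2-[(1R,3R)-3-ethenyl-1-hydroxy-4-methyl-4-(triethylsilyloxy)pentyl]-2-methyl-4-(2-methylpropyl)-3-[4-(triisopropylsilyl)but-3-yn-1-yl]chromane, via epoxy phenol 33 (not isolated)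
Conditions: Cs2CO3, DMF–H2O, rt; extractive work-up; then camphorsulfonic acid (10 mol%), CH2Cl2, 0 °C
Reagents that add atoms: none
Why: Carbonate cleaves only the aryl silyl ether; acid then triggers 6-exo opening of the epoxide by the phenol at the tertiary carbon C7 (favoured by both Markovnikov and Baldwin criteria) with inversion. This closes the pyran ring and sets C7 with CH3 trans to H8; the descriptor reads S here only because C6 now bears oxygen.

Step 19
Reactants: 34 chroman alcohol (C6–OH)
Product: 36 O-[C6 of chroman 34] S-methyl carbonodithioate (xanthate of 34), via sodium xanthate 35 (not isolated)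
Conditions: NaH, CS2, THF, 0 °C → rt; then MeI
Reagents that add atoms: carbon disulfide, S=C=S; iodomethane, CI
Why: Standard xanthate formation from a hindered secondary alcohol (alkoxide, CS2, S-methylation).

Step 20
Reactants: 36 xanthate of 34
Product: 37 (2R,3S,4R)-5,7-diethoxy-2-[(3R)-3-ethenyl-4-methyl-4-(triethylsilyloxy)pentyl]-2-methyl-4-(2-methylpropyl)-3-[4-(triisopropylsilyl)but-3-yn-1-yl]chromane
Conditions: Bu3SnH (0.3 M), AIBN, toluene, 90 °C
Reagents that add atoms: none
Why: Barton–McCombie deoxygenation removes the C6 oxygen; the high Bu3SnH concentration is chosen so that hydrogen transfer to the C6 radical outruns 6-exo cyclisation onto the alkyne and loss of the β-aryloxy group.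

Step 21
Reactants: 37 diethoxychroman
Product: 38 6,8-dibromo derivative of 37 (bromine on Ar3 and Ar5)
Conditions: N-bromosuccinimide (2.1 equiv), MeCN, −20 → 0 °C, dark
Reagents that add atoms: N-bromosuccinimide, O=C1CCC(=O)N1Br
Why: Electrophilic aromatic bromination; Ar3 and Ar5 are the only free positions of the trialkoxyarene and react far faster than the vinyl group.

Step 22
Reactants: 38 6,8-dibromo-5,7-diethoxychroman
Product: 41 5,7-diethoxy-6,8-diformyl chroman (CHO on Ar3 and Ar5; side chains as in 37), via aryldilithium 39 (not isolated), via bis(aminoalkoxide) 40 (not isolated)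
Conditions: t-BuLi (4.4 equiv), THF, −78 °C; DMF (6 equiv), −78 → 0 °C; aq. NH4Cl
Reagents that add atoms: N,N-dimethylformamide, CN(C)C=O
Why: Twofold bromine–lithium exchange and formylation with DMF; each aryllithium is flanked by two oxygens, and no Lewis acid touches the tertiary ethers.

Step 23
Reactants: 41 5,7-diethoxy-6,8-diformyl chroman
Product: 42 (2R,3S,4R)-2-[(3R)-3-ethenyl-4-methyl-4-(triethylsilyloxy)pentyl]-5,7-dihydroxy-2-methyl-4-(2-methylpropyl)-3-[4-(triisopropylsilyl)but-3-yn-1-yl]chromane-6,8-dicarbaldehyde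
Conditions: NaSEt (8 equiv), DMF, 90 °C; dilute aq. HCl work-up
Reagents that add atoms: none
Why: Nucleophilic dealkylation by SN2 attack of thiolate at the ethyl groups; both ethers are activated by ortho and para formyl groups, and the tertiary C7–O bond cannot react by SN2.

Step 24
Reactants: 42 silyl-protected dihydroxy dialdehyde
Product: 43 (2R,3S,4R)-3-(but-3-yn-1-yl)-2-[(3R)-3-ethenyl-4-hydroxy-4-methylpentyl]-5,7-dihydroxy-2-methyl-4-(2-methylpropyl)chromane-6,8-dicarbaldehyde
Conditions: Bu4NF (4 equiv), THF, 0 °C → rt; aq. NH4Cl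
Reagents that add atoms: none
Why: Fluoride-mediated desilylation frees the terminal alkyne and the tertiary alcohol in one operation.

Step 25
Reactants: 43 enyne
Product: 45 target CNP0479784.1 (4R,7R,8S,11R), via triene 44 (not isolated)
Conditions: second-generation Grubbs catalyst (H2IMes)(PCy3)Cl2Ru=CHPh (10 mol%), ethylene (1 atm), CH2Cl2, rt; then argon sparge, dilution to 1 mM, further catalyst (10 mol%), 40 °C
Reagents that add atoms: ethylene, C=C
Why: Ethylene–alkyne cross-enyne metathesis gives the 2-substituted butadiene 44, whose monosubstituted vinyl group then undergoes ring-closing metathesis with the C4 vinyl group and releases ethylene. Closure is expected in the endo sense because the 1,1-disubstituted alkene is the less reactive partner, and the ten-membered ring should enforce the Z C2=C3 alkene.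

## Compound list

1 | prenol (3-methylbut-2-en-1-ol) | CC(C)=CCO | starting material
2 | (R)-(3,3-dimethyloxiran-2-yl)methanol | OC[C@H]1OC1(C)C | intermediate
3 | (S)-2-ethenyl-3-methylbutane-1,3-diol | C=C[C@H](C(C)(C)O)CO | intermediate
4 | (R)-3-(iodomethyl)-2-methylpent-4-en-2-ol | C=C[C@H](C(C)(C)O)CI | intermediate
5 | (R)-triethyl{[3-(iodomethyl)-2-methylpent-4-en-2-yl]oxy}silane | C=C[C@H](C(C)(C)O[Si](CC)(CC)CC)CI | intermediate
6 | ethynyltriisopropylsilane | C#C[Si](C(C)C)(C(C)C)C(C)C | starting material
7 | oxetane | C1COC1 | starting material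
8 | lithium (triisopropylsilyl)acetylide (not isolated) | [Li]C#C[Si](C(C)C)(C(C)C)C(C)C | intermediate
9 | 5-(triisopropylsilyl)pent-4-yn-1-ol | OCCCC#C[Si](C(C)C)(C(C)C)C(C)C | intermediate
10 | 5-(triisopropylsilyl)pent-4-ynal | O=CCCC#C[Si](C(C)C)(C(C)C)C(C)C | intermediate
11 | 2-(triphenylphosphoranylidene)propanal | CC(C=O)=P(c1ccccc1)(c1ccccc1)c1ccccc1 | starting material
12 | (E)-2-methyl-7-(triisopropylsilyl)hept-2-en-6-ynal | O=C/C(C)=C/CCC#C[Si](C(C)C)(C(C)C)C(C)C | intermediate
13 | [(2R)-2-ethenyl-3-methyl-3-(triethylsilyloxy)butyl]lithium (not isolated) | [Li]C[C@H](C=C)C(C)(C)O[Si](CC)(CC)CC | intermediate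
14 | (3R,6E)-3-ethenyl-2,6-dimethyl-2-(triethylsilyloxy)-11-(triisopropylsilyl)undec-6-en-10-yn-5-ol, C6 epimers | OC(C[C@H](C=C)C(C)(C)O[Si](CC)(CC)CC)/C(C)=C/CCC#C[Si](C(C)C)(C(C)C)C(C)C | intermediate
15 | (3R,6E)-3-ethenyl-2,6-dimethyl-2-(triethylsilyloxy)-11-(triisopropylsilyl)undec-6-en-10-yn-5-one | O=C(C[C@H](C=C)C(C)(C)O[Si](CC)(CC)CC)/C(C)=C/CCC#C[Si](C(C)C)(C(C)C)C(C)C | intermediate
16 | (3R,5S,6E)-3-ethenyl-2,6-dimethyl-2-(triethylsilyloxy)-11-(triisopropylsilyl)undec-6-en-10-yn-5-ol | O[C@@H](C[C@H](C=C)C(C)(C)O[Si](CC)(CC)CC)/C(C)=C/CCC#C[Si](C(C)C)(C(C)C)C(C)C | intermediate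
17 | 4-methylpentanoic acid | CC(C)CCC(=O)O | starting material
18 | (3R,5S,6E)-3-ethenyl-2,6-dimethyl-2-(triethylsilyloxy)-11-(triisopropylsilyl)undec-6-en-10-yn-5-yl 4-methylpentanoate | CC(C)CCC(=O)O[C@@H](C[C@H](C=C)C(C)(C)O[Si](CC)(CC)CC)/C(C)=C/CCC#C[Si](C(C)C)(C(C)C)C(C)C | intermediate
19 | (E)-trimethylsilyl ketene acetal of ester 18 (isobutyl trans to OSiMe3; not isolated) | CC(C)C/C=C(/O[Si](C)(C)C)O[C@@H](C[C@H](C=C)C(C)(C)O[Si](CC)(CC)CC)/C(C)=C/CCC#C[Si](C(C)C)(C(C)C)C(C)C | intermediate
20 | (2R,3S,4E,7R)-7-ethenyl-4,8-dimethyl-2-(2-methylpropyl)-8-(triethylsilyloxy)-3-[4-(triisopropylsilyl)but-3-yn-1-yl]non-4-enoic acid (Q–CO2H) | OC(=O)[C@H](CC(C)C)[C@@H](/C(C)=C/C[C@H](C=C)C(C)(C)O[Si](CC)(CC)CC)CCC#C[Si](C(C)C)(C(C)C)C(C)C | intermediate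
21 | acid chloride Q–COCl (not isolated) | ClC(=O)[C@H](CC(C)C)[C@@H](/C(C)=C/C[C@H](C=C)C(C)(C)O[Si](CC)(CC)CC)CCC#C[Si](C(C)C)(C(C)C)C(C)C | intermediate
22 | diazoketone Q–C(=O)CHN2 | [N-]=[N+]=CC(=O)[C@H](CC(C)C)[C@@H](/C(C)=C/C[C@H](C=C)C(C)(C)O[Si](CC)(CC)CC)CCC#C[Si](C(C)C)(C(C)C)C(C)C | intermediate
23 | ethoxyacetylene | CCOC#C | starting material
24 | alkylketene Q–CH=C=O (not isolated) | O=C=C[C@H](CC(C)C)[C@@H](/C(C)=C/C[C@H](C=C)C(C)(C)O[Si](CC)(CC)CC)CCC#C[Si](C(C)C)(C(C)C)C(C)C | intermediate
25 | 3-ethoxy-4-Q-cyclobut-2-en-1-one (ring CH as a mixture) | CCOC1=CC(=O)C1[C@H](CC(C)C)[C@@H](/C(C)=C/C[C@H](C=C)C(C)(C)O[Si](CC)(CC)CC)CCC#C[Si](C(C)C)(C(C)C)C(C)C | intermediate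
26 | vinylketene O=C=CH–C(OEt)=CH–Q (Q trans to the ketene carbon; not isolated) | O=C=C/C(OCC)=C/[C@H](CC(C)C)[C@@H](/C(C)=C/C[C@H](C=C)C(C)(C)O[Si](CC)(CC)CC)CCC#C[Si](C(C)C)(C(C)C)C(C)C | intermediate
27 | 3-ethoxy-4-[1-ethoxy-2-Q-ethenyl]cyclobut-2-en-1-one (not isolated) | CCOC1=CC(=O)C1/C(OCC)=C/[C@H](CC(C)C)[C@@H](/C(C)=C/C[C@H](C=C)C(C)(C)O[Si](CC)(CC)CC)CCC#C[Si](C(C)C)(C(C)C)C(C)C | intermediate
28 | dienylketene O=C=CH–C(OEt)=CH–C(OEt)=CH–Q (central alkene cis; not isolated) | O=C=C/C(OCC)=C\C(OCC)=C\[C@H](CC(C)C)[C@@H](/C(C)=C/C[C@H](C=C)C(C)(C)O[Si](CC)(CC)CC)CCC#C[Si](C(C)C)(C(C)C)C(C)C | intermediate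
29 | 3,5-diethoxy-6-Q-cyclohexa-2,4-dien-1-one (not isolated) | O=C1C=C(OCC)C=C(OCC)C1[C@H](CC(C)C)[C@@H](/C(C)=C/C[C@H](C=C)C(C)(C)O[Si](CC)(CC)CC)CCC#C[Si](C(C)C)(C(C)C)C(C)C | intermediate
30 | 3,5-diethoxy-2-Q-phenol | CCOc1cc(OCC)c(c(O)c1)[C@H](CC(C)C)[C@@H](/C(C)=C/C[C@H](C=C)C(C)(C)O[Si](CC)(CC)CC)CCC#C[Si](C(C)C)(C(C)C)C(C)C | intermediate
31 | tert-butyl(3,5-diethoxy-2-Q-phenoxy)dimethylsilane | CCOc1cc(OCC)c(c(O[Si](C)(C)C(C)(C)C)c1)[C@H](CC(C)C)[C@@H](/C(C)=C/C[C@H](C=C)C(C)(C)O[Si](CC)(CC)CC)CCC#C[Si](C(C)C)(C(C)C)C(C)C | intermediate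
32 | (6R,7R)-epoxide of 31 | CCOc1cc(OCC)c(c(O[Si](C)(C)C(C)(C)C)c1)[C@H](CC(C)C)[C@@H]([C@@]2(C)O[C@@H]2C[C@H](C=C)C(C)(C)O[Si](CC)(CC)CC)CCC#C[Si](C(C)C)(C(C)C)C(C)C | intermediate
33 | (6R,7R)-epoxy phenol (32 without the aryl silyl group; not isolated) | CCOc1cc(OCC)c(c(O)c1)[C@H](CC(C)C)[C@@H]([C@@]2(C)O[C@@H]2C[C@H](C=C)C(C)(C)O[Si](CC)(CC)CC)CCC#C[Si](C(C)C)(C(C)C)C(C)C | intermediate
34 | (2S,3S,4R)-5,7-diethoxy-2-[(1R,3R)-3-ethenyl-1-hydroxy-4-methyl-4-(triethylsilyloxy)pentyl]-2-methyl-4-(2-methylpropyl)-3-[4-(triisopropylsilyl)but-3-yn-1-yl]chromane | C=C[C@H](C(C)(C)O[Si](CC)(CC)CC)C[C@@H](O)[C@@]2(C)Oc3cc(OCC)cc(OCC)c3[C@H](CC(C)C)[C@@H]2CCC#C[Si](C(C)C)(C(C)C)C(C)C | intermediate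
35 | sodium xanthate of 34 (not isolated) | C=C[C@H](C(C)(C)O[Si](CC)(CC)CC)C[C@@H](OC(=S)[S-])[C@@]2(C)Oc3cc(OCC)cc(OCC)c3[C@H](CC(C)C)[C@@H]2CCC#C[Si](C(C)C)(C(C)C)C(C)C.[Na+] | intermediate
36 | S-methyl xanthate of 34 (O-alkyl S-methyl carbonodithioate at C6) | C=C[C@H](C(C)(C)O[Si](CC)(CC)CC)C[C@@H](OC(=S)SC)[C@@]2(C)Oc3cc(OCC)cc(OCC)c3[C@H](CC(C)C)[C@@H]2CCC#C[Si](C(C)C)(C(C)C)C(C)C | intermediate
37 | (2R,3S,4R)-5,7-diethoxy-2-[(3R)-3-ethenyl-4-methyl-4-(triethylsilyloxy)pentyl]-2-methyl-4-(2-methylpropyl)-3-[4-(triisopropylsilyl)but-3-yn-1-yl]chromane | C=C[C@H](C(C)(C)O[Si](CC)(CC)CC)CC[C@@]2(C)Oc3cc(OCC)cc(OCC)c3[C@H](CC(C)C)[C@@H]2CCC#C[Si](C(C)C)(C(C)C)C(C)C | intermediate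
38 | 6,8-dibromo derivative of 37 | C=C[C@H](C(C)(C)O[Si](CC)(CC)CC)CC[C@@]2(C)Oc3c(Br)c(OCC)c(Br)c(OCC)c3[C@H](CC(C)C)[C@@H]2CCC#C[Si](C(C)C)(C(C)C)C(C)C | intermediate
39 | 6,8-dilithio derivative of 37 (not isolated) | C=C[C@H](C(C)(C)O[Si](CC)(CC)CC)CC[C@@]2(C)Oc3c([Li])c(OCC)c([Li])c(OCC)c3[C@H](CC(C)C)[C@@H]2CCC#C[Si](C(C)C)(C(C)C)C(C)C | intermediate
40 | bis(lithium dimethylaminoalkoxide) adduct of 39 with DMF (not isolated) | C=C[C@H](C(C)(C)O[Si](CC)(CC)CC)CC[C@@]2(C)Oc3c(C(O[Li])N(C)C)c(OCC)c(C(O[Li])N(C)C)c(OCC)c3[C@H](CC(C)C)[C@@H]2CCC#C[Si](C(C)C)(C(C)C)C(C)C | intermediate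
41 | 5,7-diethoxy-6,8-dicarbaldehyde derivative of 37 | C=C[C@H](C(C)(C)O[Si](CC)(CC)CC)CC[C@@]2(C)Oc3c(C=O)c(OCC)c(C=O)c(OCC)c3[C@H](CC(C)C)[C@@H]2CCC#C[Si](C(C)C)(C(C)C)C(C)C | intermediate
42 | (2R,3S,4R)-2-[(3R)-3-ethenyl-4-methyl-4-(triethylsilyloxy)pentyl]-5,7-dihydroxy-2-methyl-4-(2-methylpropyl)-3-[4-(triisopropylsilyl)but-3-yn-1-yl]chromane-6,8-dicarbaldehyde | C=C[C@H](C(C)(C)O[Si](CC)(CC)CC)CC[C@@]2(C)Oc3c(C=O)c(O)c(C=O)c(O)c3[C@H](CC(C)C)[C@@H]2CCC#C[Si](C(C)C)(C(C)C)C(C)C | intermediate
43 | (2R,3S,4R)-3-(but-3-yn-1-yl)-2-[(3R)-3-ethenyl-4-hydroxy-4-methylpentyl]-5,7-dihydroxy-2-methyl-4-(2-methylpropyl)chromane-6,8-dicarbaldehyde | C=C[C@H](C(C)(C)O)CC[C@@]2(C)Oc3c(C=O)c(O)c(C=O)c(O)c3[C@H](CC(C)C)[C@@H]2CCC#C | intermediate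
44 | triene: 43 with the but-3-ynyl group converted to 3-methylidenepent-4-en-1-yl (not isolated) | C=C[C@H](C(C)(C)O)CC[C@@]2(C)Oc3c(C=O)c(O)c(C=O)c(O)c3[C@H](CC(C)C)[C@@H]2CCC(=C)C=C | intermediate
45 | CNP0479784.1, (4R,7R,8S,11R) | C=C1/C=C\[C@H](C(C)(C)O)CC[C@@]2(C)Oc3c(C=O)c(O)c(C=O)c(O)c3[C@H](CC(C)C)[C@@H]2CC1 | target

## Step count and risk

Total: 25 steps. Longest linear sequence: 22 steps (steps 1–4 and 8–25).

**Step 15 (key step).** The most likely failure is stalled conversion: the donor-stabilised cyclobutenone opens slowly, ethoxyacetylene is lost by thermal retro-ene fragmentation at the same temperature, and the product phenol captures the vinylketene. The fallback inverts the roles of the partners so that the chain sits on the alkyne. It sets out from acid **20**: esterification (Me3SiCHN2, MeOH) gives methyl ester F1; Kowalski homologation (CH2Br2/LiTMP, then LiHMDS, then n-BuLi) gives lithium ynolate F2, which is O-silylated with i-Pr3SiCl to siloxyalkyne F3. Heating F3 with commercial 3-ethoxycyclobut-2-en-1-one (CCOC1=CC(=O)C1) in toluene should give resorcinol-type phenol F4 by the same annulation manifold. Ethylation of the free hydroxyl (EtI, K2CO3) gives diethyl ether F5, and selective fluoride cleavage of the aryl silyl ether (Bu4NF, 1 equiv, 0 °C) returns to phenol **30**. This path also bypasses steps 13 and 14.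

**Step 25.** The most likely failure is oligomerisation or a stalled ring closure: ten-membered ring strain meets a hindered allylic vinyl group, and the salicylaldehyde-type OH/CHO pairs can sequester the ruthenium carbene. The fallback moves ring closure ahead of the arene end game. It sets out from dibromide **38**: fluoride desilylation gives bromo enyne F6; ethylene-mediated enyne metathesis as in step 25 passes through triene F7 to macrocyclic dibromide F8; bromine–lithium exchange and DMF (one extra equivalent of t-BuLi for the alkoxide) give macrocyclic diethoxy dialdehyde F9; thiolate de-ethylation at the lowest workable temperature returns to target **45**. The price is that the last step is run on the diene.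

**Step 14.** The most likely failure is loss of the hindered aldoketene to dimerisation, or carbene side reactions (C–H insertion, cyclopropanation of the chain alkenes), before the cycloaddition. The fallback generates the ketene by dehydrochlorination. It sets out from diazoketone **22**: silver-catalysed Wolff rearrangement (PhCO2Ag, Et3N, aqueous THF) gives homologous acid F10; Ghosez's reagent gives acid chloride F11; slow addition of Et3N in the presence of excess **23** returns to cyclobutenone **25**.

**Step 17.** The most likely failure is poor facial selectivity if the catalyst's preference is mismatched with the adjacent C8 centre, together with competing oxidation of the very electron-rich arene. The fallback abandons the epoxide: it sets out from phenol **30** and uses a Brønsted acid-catalysed Markovnikov hydroalkoxylation (camphorsulfonic acid, toluene, 60 °C) across C6=C7. This should give chroman **37** together with its C7 epimer F12, which is removed by chromatography. It saves steps 16–20 at the cost of C7 control.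

**Step 23.** The most likely failure is incomplete cleavage of the second ethyl ether once the first phenoxide has formed, or elimination across the activated C7–O bond at the temperature required. The fallback changes the order: it sets out from **37**, de-ethylates first (NaSEt, DMF, 150 °C) to dihydroxychroman F13, and then installs both formyl groups on the free phenols by Vilsmeier–Haack reaction (POCl3, DMF, MeCN, 0 °C → rt), returning at **42**.

## Further compounds

F1 | step 15 | methyl ester of acid 20 (Q–CO2Me) | COC(=O)[C@H](CC(C)C)[C@@H](/C(C)=C/C[C@H](C=C)C(C)(C)O[Si](CC)(CC)CC)CCC#C[Si](C(C)C)(C(C)C)C(C)C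
F2 | step 15 | lithium ynolate Q–C≡C–OLi | [Li]OC#C[C@H](CC(C)C)[C@@H](/C(C)=C/C[C@H](C=C)C(C)(C)O[Si](CC)(CC)CC)CCC#C[Si](C(C)C)(C(C)C)C(C)C
F3 | step 15 | siloxyalkyne Q–C≡C–OSi(i-Pr)3 | CC(C)[Si](C(C)C)(C(C)C)OC#C[C@H](CC(C)C)[C@@H](/C(C)=C/C[C@H](C=C)C(C)(C)O[Si](CC)(CC)CC)CCC#C[Si](C(C)C)(C(C)C)C(C)C
F4 | step 15 | 5-ethoxy-2-Q-3-(triisopropylsilyloxy)phenol | CCOc1cc(O)c(c(O[Si](C(C)C)(C(C)C)C(C)C)c1)[C@H](CC(C)C)[C@@H](/C(C)=C/C[C@H](C=C)C(C)(C)O[Si](CC)(CC)CC)CCC#C[Si](C(C)C)(C(C)C)C(C)C
F5 | step 15 | (3,5-diethoxy-2-Q-phenoxy)triisopropylsilane | CCOc1cc(OCC)c(c(O[Si](C(C)C)(C(C)C)C(C)C)c1)[C@H](CC(C)C)[C@@H](/C(C)=C/C[C@H](C=C)C(C)(C)O[Si](CC)(CC)CC)CCC#C[Si](C(C)C)(C(C)C)C(C)C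
F6 | step 25 | 6,8-dibromo-5,7-diethoxy enyne (38 without both silyl groups) | C=C[C@H](C(C)(C)O)CC[C@@]2(C)Oc3c(Br)c(OCC)c(Br)c(OCC)c3[C@H](CC(C)C)[C@@H]2CCC#C
F7 | step 25 | triene from F6 (but-3-ynyl converted to 3-methylidenepent-4-en-1-yl) | C=C[C@H](C(C)(C)O)CC[C@@]2(C)Oc3c(Br)c(OCC)c(Br)c(OCC)c3[C@H](CC(C)C)[C@@H]2CCC(=C)C=C
F8 | step 25 | macrocyclic dibromide (45 with Br in place of CHO and OEt in place of OH) | C=C1/C=C\[C@H](C(C)(C)O)CC[C@@]2(C)Oc3c(Br)c(OCC)c(Br)c(OCC)c3[C@H](CC(C)C)[C@@H]2CC1
F9 | step 25 | macrocyclic diethoxy dialdehyde (di-O-ethyl ether of 45) | C=C1/C=C\[C@H](C(C)(C)O)CC[C@@]2(C)Oc3c(C=O)c(OCC)c(C=O)c(OCC)c3[C@H](CC(C)C)[C@@H]2CC1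
F10 | step 14 | homologous acid Q–CH2–CO2H | OC(=O)C[C@H](CC(C)C)[C@@H](/C(C)=C/C[C@H](C=C)C(C)(C)O[Si](CC)(CC)CC)CCC#C[Si](C(C)C)(C(C)C)C(C)C
F11 | step 14 | homologous acid chloride Q–CH2–COCl | ClC(=O)C[C@H](CC(C)C)[C@@H](/C(C)=C/C[C@H](C=C)C(C)(C)O[Si](CC)(CC)CC)CCC#C[Si](C(C)C)(C(C)C)C(C)C
F12 | step 17 | C7 epimer of chroman 37 | C=C[C@H](C(C)(C)O[Si](CC)(CC)CC)CC[C@]2(C)Oc3cc(OCC)cc(OCC)c3[C@H](CC(C)C)[C@@H]2CCC#C[Si](C(C)C)(C(C)C)C(C)C
F13 | step 23 | 5,7-dihydroxy analogue of 37 | C=C[C@H](C(C)(C)O[Si](CC)(CC)CC)CC[C@@]2(C)Oc3cc(O)cc(O)c3[C@H](CC(C)C)[C@@H]2CCC#C[Si](C(C)C)(C(C)C)C(C)C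
A1 | alternative 1 | complete carbocycle on the dimethoxychroman (target without formyl groups, phenols as methyl ethers) | C=C1/C=C\[C@H](C(C)(C)O)CC[C@@]2(C)Oc3cc(OC)cc(OC)c3[C@H](CC(C)C)[C@@H]2CC1
A2 | alternative 2 | 2-methyl-2-vinylchroman with C7, C8 and C11 set | C=C[C@@]2(C)Oc3cc(OC)cc(OC)c3[C@H](CC(C)C)[C@@H]2CCCO[Si](C)(C)C(C)(C)C
A3 | alternative 3 | ten-membered cis-enone (C1 ketone) fused to the dimethoxychroman | O=C1/C=C\[C@H](C(C)(C)O[Si](CC)(CC)CC)CC[C@@]2(C)Oc3cc(OC)cc(OC)c3[C@H](CC(C)C)[C@@H]2CC1
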